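## The problem

The target is a spiro[5.5]undecane of the chamigrene type. With the skeleton numbered C1 to C14, ring A is C6–C1H2–C2HBr–C3(CH3)Cl–C4H2–C5H2 and ring B is C6–C7(=C14H2)–C8(=O)–C9H=C10Br–C11(CH3)2; the rings meet at quaternary C6, which stands next to quaternary C11, so a congested pair of fully substituted carbons has to be forged. Of the three stereocentres (C2, C3, C6), C6 is stereogenic only because the two arms of ring A differ, so it must be set while C1/C2 and C5/C4 are distinguishable and must never pass through a ring A with a local mirror plane. C6 could in principle direct the halogens, but an untethered Br–Cl addition to a C2=C3 alkene gets from its bromonium ion only the regiochemistry (Br on secondary C2, Cl on tertiary C3) and the anti relationship; the two faces are flanked by C7 and C11, both fully substituted, and are hardly differentiated. Ring B carries its bromine on C10, the enone carbon beside the gem-dimethyl group; this is the more hindered end of the C8–C9–C10 unit, so halogenation of a precursor with oxygen at both ends would go to the wrong carbon. The cross-conjugated methylene dienone, the vinylogous acyl bromide and the tertiary chloride anti to a secondary bromide will not stand strong base, hydride, low-valent metals or prolonged Lewis acid, so they must appear late. The feature that opens a way through is that C7 lies 1,4 across ring A from C3: an oxygen on C7 can reach C3 only from the face on which C7 stands, closing a 2-oxabicyclo[2.2.2]octane as in 1,8-cineole, and in the target chlorine sits on exactly that face and bromine on the other. Because C7 also carries C14, the same oxygen can later leave as water and uncover the methylene group.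

## Retrosynthesis

**33 to 32 (C7=C14).** The methylene dienone is the most fragile group and is made last, by dehydration of tertiary carbinol 32. Only C14 carries hydrogens beta to C7 (C6 is quaternary, C8 a carbonyl), so there is no regiochemical choice. A Mannich-type methylenation would be shorter, but it would leave no oxygen on C7 for the tether. The forward step must be neutral enough to spare the C3 chloride.

**32 to 31 (C3–Cl).** The C3–Cl bond is traced to the C3–O bond of bridged ether 31. In 31 the C2–Br bond is antiperiplanar to C3–O, so loss of oxygen should regenerate a bromonium ion on the C11 face and chloride has to enter from the C7 face. Direct chloride delivery to a free bromonium ion would give the same regiochemistry but no facial control. The forward step must ionise C3–O and not C7–O; the C8 carbonyl beside C7 argues for that.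

**31 to 30 (C2–Br and C3–O, key step).** Both bonds are cut together, opening the oxabicycle to tertiary alcohol 30 with a C2=C3 alkene. Other tether sites do not reach: C11 has no handle, and an oxygen on C14 would have to close a larger ring. The precursor has lost one ring and two stereocentres; the step asks that the brominating agent find the ring A alkene and not the electron-poor bromoenone.

**30 to 28 to 26 (C7–O, C7–C14).** The carbinol oxygen and the C14 methyl are introduced by two enolate reactions on bromoenone 26, methylation to 28 and then hydroxylation to 30. C7 is the only enolisable position of 26. Carrying a C7 oxygen from an early stage would drag an uncontrolled stereocentre through most of the route.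

**26 back to 20 (C10–Br).** The bromine is placed on C10 by way of the enol triflate 23 of a C10 ketone while C8 is held at the alcohol level (silyl ether 21). C11 is quaternary, so the ketone can enolise only toward C9 and the halogen cannot end up at C8. Holding C8 and C10 at the ketone level together is avoided, because bromide would then enter at the less hindered C8. The price is four functional-group steps (21, 23, 24, 25); the gain is certainty about the regiochemistry.

**20 to 19 to 18 to 17 (C8–C9, C9–C10).** Ring B is opened at C8–C9 by a retro-aldol to keto aldehyde 19, then at C9–C10 by removing the methyl group that methyllithium adds to lactone 17. The lactone carbonyl is C10 and the lactone CH2–O is C8, so both oxygens of ring B are differentiated from the start.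

**17 to 16 to 14 to 13 (ring A).** The C3 methyl comes from cross-coupling of enol triflate 16, which comes from enone 14 by conjugate reduction and trapping, and 14 from alkene 13 by allylic oxidation. A plain isomerisation of the alkene into the C2=C3 position was rejected: C2=C3 and C3=C4 isomers differ only in the sense of C6, so equilibration would racemise. The enolate from 1,4-reduction is regiodefined.

**13 to 10 (C8–O).** The lactone arises from hydroboration of the vinyl group of acid 10. It protects the C8 hydroxyl and the C10 carboxyl through the ring A steps at no cost in steps.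

**10 to 7 to 5 + 6 (C6–C11).** The bond between the two quaternary carbons is cut by an Ireland–Claisen transform to ester 7 of allylic alcohol 5 and isobutyryl chloride 6. Alkylation of a ring A enolate at C6 would see no facial difference, whereas the sigmatropic shift relays a carbinol stereocentre to C6 and leaves the alkene on a defined arm of ring A.

**5 to 4 to 1 + 2.** Alcohol 5 comes from dienone 4 by enantioselective reduction, and 4 from 3-ethoxycyclohex-2-en-1-one 1 and vinylmagnesium bromide 2 by addition and hydrolytic transposition.

## Roads not taken

**Alternative 1:** This road cuts C6–C11 in a bromonium-initiated cation–olefin cyclisation. A chiral Lewis base with NBS would form the C10=C11 bromonium ion of an open-chain diene, the tetrasubstituted C6=C7 alkene would attack C11, and loss of a proton from C14 would give A1. One step would make ring B, the quaternary pair, the C10–Br bond and the methylene group, and in convergence it beats the chosen plan. Its weak points for this target: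
- enantioselective bromonium cyclisations that end on a tetrasubstituted alkene and create vicinal quaternary carbons are thinly supported;
- the proton must leave from C14 and not from C8;
- A1 has a secondary sp3 bromide at C10 and no oxygen at C8, so reaching the bromoenone means oxidising C8 and dehydrogenating C9–C10 without eliminating HBr;
- ring A must still be closed from the acetoxymethyl and ketal arms and then halogenated with no directing group.

The chosen plan is longer, but every stereocentre and the C10 bromine have a defined origin.

**Alternative 2:** This road cuts C5–C6 and C1=C2 in a Robinson-type spiroannulation. A chiral primary amine with an acid would turn racemic aldehyde A3 into its enamine, which adds to methyl vinyl ketone A4; aldol condensation then gives spiro enone A2. The step is catalytic and sets C6 from simple materials. A2 carries the same ring A enone as 14, which the chosen route reaches only in step 6, so the front end is clearly shorter. Its weak points: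
- the aldehyde carbon is flanked by the gem-dimethyl carbon, so enamine formation and a Michael addition that builds vicinal quaternary carbons are at the edge of what such catalysts manage;
- ring B of A2 has oxygen only at C10, so C8 would need a late allylic oxidation beside the ring A alkene, and C7 is unfunctionalised.

Against the shorter start, the chosen plan sets a chirality transfer that does not depend on a demanding catalytic step and a ring B whose C8 and C10 oxygens are in place and distinct from the outset.

**Alternative 3:** This road cuts C10–C11 in a late radical closure. Fe(acac)3 with PhSiH3 would transfer a hydrogen atom to the isopropenyl group of bromoynone A6, and the tertiary C11 radical would add to the bromine-bearing alkyne carbon to give bromoenone A5, which lacks only the C7 methylene. It forms the hindered C10–C11 bond and the bromoenone with unambiguous regiochemistry in one step; here it is better than the chosen plan, which spends steps 12 to 16 on the same problem. Its weak points: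
- the ring A bromochloride must already be present in A6, and with C7 a plain CH2 there is no oxygen to tether, so the facial problem of the Br–Cl addition is only moved earlier;
- the radical conditions must tolerate a secondary bromide, a tertiary chloride and a bromoalkyne, and the closure must prefer the six-membered mode over attack at C9.

The chosen plan sets against it the tether-controlled halogenation and polar steps whose selectivities are predictable.

Key step: step 19

Convention: locants C1 to C14 in the text are those of the target skeleton; systematic names in the compound list use their own locants.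

Assumption: C8 in 20, 21 and 23–25 and C7 in 28 are transient stereocentres formed without control and are written without descriptor. C7 in 30–32 is drawn as one epimer; its C7 epimer is expected to form alongside in step 18, to behave alike in steps 19 and 20 and to converge on 33 in step 21.

Remark: 18 is written as the open hydroxy ketone; it is expected to exist largely as its cyclic hemiketal.

## Route

Step 1
Reactants: 1 3-ethoxycyclohex-2-en-1-one; 2 vinylmagnesium bromide
Product: 4 3-vinylcyclohex-2-en-1-one, via tertiary carbinol 3 (not isolated)
Conditions: THF, 0 °C; then 1 M HCl, 0 °C to rt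
Reagents that add atoms: none
Why: Stork–Danheiser sequence: 1,2-addition of the Grignard reagent to the vinylogous ester, then acid hydrolysis of the enol ether and loss of water give the transposed dienone; no stereocentre is formed.

Step 2
Reactants: 4 3-vinylcyclohex-2-en-1-one
Product: 5 (R)-3-vinylcyclohex-2-en-1-ol
Conditions: (S)-2-methyl-CBS-oxazaborolidine (15 mol %), catecholborane, toluene, −78 °C; then aq. NaOH
Reagents that add atoms: none
Why: Corey–Bakshi–Shibata reduction; the carbonyl binds the catalyst with its larger sp2 (dienyl) side away from the boron substituent, and hydride delivery to the exposed face should give the (R)-carbinol. Catecholborane at low temperature avoids hydroboration of the diene.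

Step 3
Reactants: 5 (R)-3-vinylcyclohex-2-en-1-ol; 6 isobutyryl chloride
Product: 7 (R)-3-vinylcyclohex-2-en-1-yl 2-methylpropanoate
Conditions: Et3N, DMAP (cat.), CH2Cl2, 0 °C
Reagents that add atoms: none
Why: DMAP-catalysed acylation of a secondary allylic alcohol; the carbinol centre is not touched.

Step 4
Reactants: 7 (R)-3-vinylcyclohex-2-en-1-yl 2-methylpropanoate
Product: 10 2-methyl-2-[(1R)-1-vinylcyclohex-2-en-1-yl]propanoic acid, via silyl ketene acetal 8 (not isolated), via trimethylsilyl ester 9 (not isolated)
Conditions: LiN(i-Pr)2, THF, −78 °C; Me3SiCl; −78 to 60 °C; then 1 M HCl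
Reagents that add atoms: none
Why: Ireland–Claisen rearrangement; the [3,3] shift is suprafacial across the ring allyl unit, so the C6–C11 bond forms on the face that carried the C–O bond, relaying the carbinol chirality to quaternary C6 and moving the ring alkene to C1=C2. The isobutyrate has no enolate geometry to control, and the reaction type is established for vicinal quaternary carbons.

Step 5
Reactants: 10 2-methyl-2-[(1R)-1-vinylcyclohex-2-en-1-yl]propanoic acid
Product: 13 (6R)-1,1-dimethyl-3-oxaspiro[5.5]undec-7-en-2-one, via bis-boron adduct 11 (not isolated), via hydroxy acid 12 (not isolated)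
Conditions: 9-BBN (2.2 equiv), THF, 0 °C to rt; NaOH, H2O2; then 2 M HCl, rt
Reagents that add atoms: hydrogen peroxide, OO
Why: Anti-Markovnikov hydroboration–oxidation; 9-BBN selects the monosubstituted vinyl group over the cis-disubstituted ring alkene, and the delta-hydroxy acid closes to the lactone on acidification (gem-dialkyl effect). The lactone masks the C8 hydroxyl and the C10 carboxyl through steps 6 to 8.

Step 6
Reactants: 13 (6R)-1,1-dimethyl-3-oxaspiro[5.5]undec-7-en-2-one
Product: 14 (6R)-1,1-dimethyl-3-oxaspiro[5.5]undec-7-ene-2,9-dione
Conditions: Rh2(cap)4 (1 mol %), t-BuOOH, K2CO3, CH2Cl2, rt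
Reagents that add atoms: tert-butyl hydroperoxide, CC(C)(C)OO
Why: Dirhodium-catalysed allylic oxidation with tert-butyl hydroperoxide; C3 is the only allylic CH2 (C6 is quaternary) and oxygen is taken up at the unhindered end of the allyl radical, giving the 4,4-disubstituted cyclohexenone.

Step 7
Reactants: 14 (6R)-1,1-dimethyl-3-oxaspiro[5.5]undec-7-ene-2,9-dione
Product: 16 (6S)-1,1-dimethyl-2-oxo-3-oxaspiro[5.5]undec-8-en-9-yl trifluoromethanesulfonate, via lithium enolate 15 (not isolated)
Conditions: LiBH(s-Bu)3, THF, −78 °C; then PhNTf2, −78 °C to rt
Reagents that add atoms: N-phenylbis(trifluoromethanesulfonimide), O=S(=O)(N(c1ccccc1)S(=O)(=O)C(F)(F)F)C(F)(F)F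
Why: Conjugate reduction with a hindered borohydride and O-triflation of the enolate in the same flask; hydride adds to C1, so the enolate exists only as C2=C3–OLi, which keeps the two arms of ring A different and C6 stereogenic. The alpha-quaternary lactone should not be reduced at −78 °C.

Step 8
Reactants: 16 (6S)-1,1-dimethyl-2-oxo-3-oxaspiro[5.5]undec-8-en-9-yl trifluoromethanesulfonate
Product: 17 (6S)-1,1,9-trimethyl-3-oxaspiro[5.5]undec-8-en-2-one
Conditions: MeMgBr, Fe(acac)3 (5 mol %), THF/NMP, −30 °C
Reagents that add atoms: methylmagnesium bromide, C[Mg]Br
Why: Iron-catalysed Kumada-type coupling of an alkenyl triflate with a methyl Grignard reagent; it is fast at low temperature and tolerant of esters, and it fixes the C3 methyl on the C2=C3 alkene.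

Step 9
Reactants: 17 (6S)-1,1,9-trimethyl-3-oxaspiro[5.5]undec-8-en-2-one
Product: 18 3-[(1S)-1-(2-hydroxyethyl)-4-methylcyclohex-3-en-1-yl]-3-methylbutan-2-one
Conditions: MeLi (1.1 equiv), THF, −78 °C; then AcOH
Reagents that add atoms: methyllithium, [Li]C
Why: Mono-addition of an organolithium to a lactone; the lithium hemiketal persists at −78 °C and the neopentyl ketone set free on work-up is too hindered for a second addition. The step forms C9–C10 and makes C10 the ketone from which the vinyl bromide will come.

Step 10
Reactants: 18 3-[(1S)-1-(2-hydroxyethyl)-4-methylcyclohex-3-en-1-yl]-3-methylbutan-2-one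
Product: 19 2-[(1S)-4-methyl-1-(2-methyl-3-oxobutan-2-yl)cyclohex-3-en-1-yl]acetaldehyde
Conditions: Dess–Martin periodinane, NaHCO3, CH2Cl2, rt
Reagents that add atoms: none
Why: Dess–Martin oxidation of the primary alcohol of the open-chain tautomer; the tertiary hemiketal cannot be oxidised and drains through the equilibrium.

Step 11
Reactants: 19 2-[(1S)-4-methyl-1-(2-methyl-3-oxobutan-2-yl)cyclohex-3-en-1-yl]acetaldehyde
Product: 20 (6S)-4-hydroxy-1,1,9-trimethylspiro[5.5]undec-8-en-2-one
Conditions: K2CO3, MeOH, 0 °C
Reagents that add atoms: none
Why: Intramolecular aldol addition; only the methyl ketone enolate can close a six-membered ring (the aldehyde enolate would have to form a cyclobutane), so C8–C9 and ring B are formed. The C8 carbinol configuration is immaterial because C8 is oxidised in step 16.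

Step 12
Reactants: 20 (6S)-4-hydroxy-1,1,9-trimethylspiro[5.5]undec-8-en-2-one
Product: 21 (6S)-1,1,9-trimethyl-4-(triethylsilyloxy)spiro[5.5]undec-8-en-2-one
Conditions: Et3SiCl, imidazole, DMF, rt
Reagents that add atoms: chlorotriethylsilane, CC[Si](Cl)(CC)CC
Why: Silylation of a secondary alcohol; it blocks retro-aldol cleavage and allows the ketone to be enolised.

Step 13
Reactants: 21 (6S)-1,1,9-trimethyl-4-(triethylsilyloxy)spiro[5.5]undec-8-en-2-one
Product: 23 (6S)-1,1,9-trimethyl-4-(triethylsilyloxy)spiro[5.5]undeca-2,8-dien-2-yl trifluoromethanesulfonate, via potassium enolate 22 (not isolated)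
Conditions: KN(SiMe3)2, THF, −78 °C; then Comins' reagent, −78 °C
Reagents that add atoms: N-(5-chloropyridin-2-yl)bis(trifluoromethanesulfonimide), O=S(=O)(N(c1ccc(Cl)cn1)S(=O)(=O)C(F)(F)F)C(F)(F)F
Why: Kinetic enolisation and O-triflation; C11 is quaternary, so the ketone can enolise only toward C9 and the triflate is fixed on C10. The reactive triflating agent allows trapping at −78 °C before the silyloxy group can be eliminated.

Step 14
Reactants: 23 (6S)-1,1,9-trimethyl-4-(triethylsilyloxy)spiro[5.5]undeca-2,8-dien-2-yl trifluoromethanesulfonate
Product: 24 [(6S)-2-bromo-1,1,9-trimethylspiro[5.5]undeca-2,8-dien-4-yl]oxytriethylsilane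
Conditions: Ni(cod)2 (10 mol %), LiBr, DMA/THF, rt
Reagents that add atoms: lithium bromide, [Li+].[Br-]
Why: Nickel-catalysed exchange of an enol triflate for bromide (oxidative addition to zerovalent nickel, halide exchange, C–Br reductive elimination); bromine is placed on C10 with no regiochemical ambiguity.

Step 15
Reactants: 24 [(6S)-2-bromo-1,1,9-trimethylspiro[5.5]undeca-2,8-dien-4-yl]oxytriethylsilane
Product: 25 (6S)-2-bromo-1,1,9-trimethylspiro[5.5]undeca-2,8-dien-4-ol
Conditions: HF·pyridine, THF, 0 °C
Reagents that add atoms: none
Why: Fluoride cleavage of a triethylsilyl ether; the vinyl bromide and both alkenes are inert.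

Step 16
Reactants: 25 (6S)-2-bromo-1,1,9-trimethylspiro[5.5]undeca-2,8-dien-4-ol
Product: 26 (6S)-4-bromo-5,5,9-trimethylspiro[5.5]undeca-3,8-dien-2-one
Conditions: Dess–Martin periodinane, NaHCO3, CH2Cl2, 0 °C to rt
Reagents that add atoms: none
Why: Dess–Martin oxidation of an allylic alcohol gives the beta-bromoenone and removes the transient C8 stereocentre.

Step 17
Reactants: 26 (6S)-4-bromo-5,5,9-trimethylspiro[5.5]undeca-3,8-dien-2-one
Product: 28 (6S)-4-bromo-1,5,5,9-tetramethylspiro[5.5]undeca-3,8-dien-2-one, via lithium dienolate 27 (not isolated)
Conditions: LiN(i-Pr)2, THF, −78 °C; then MeI, −78 to −30 °C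
Reagents that add atoms: iodomethane, CI
Why: Kinetic alpha'-deprotonation of the enone (C7 is its only sp3 C–H position next to the carbonyl) and C-methylation of the cross-conjugated dienolate install C14. The hindered amide base should not add to the vinylogous acyl bromide, and the new C7 centre is planarised again in step 18.

Step 18
Reactants: 28 (6S)-4-bromo-1,5,5,9-tetramethylspiro[5.5]undeca-3,8-dien-2-one
Product: 30 (1R,6R)-4-bromo-1-hydroxy-1,5,5,9-tetramethylspiro[5.5]undeca-3,8-dien-2-one, via potassium enolate 29 (not isolated)
Conditions: KN(SiMe3)2, THF, −78 °C; then 2-(phenylsulfonyl)-3-phenyloxaziridine, −78 °C; then AcOH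
Reagents that add atoms: 2-(phenylsulfonyl)-3-phenyloxaziridine, O=S(=O)(c1ccccc1)N1OC1c1ccccc1
Why: Enolate hydroxylation with a Davis oxaziridine; electrophilic oxygen is transferred to C7 of the fully substituted enolate to give the tertiary alpha-ketol. The two faces of C7 differ only through the remote ring A alkene, so both C7 epimers are expected; both are usable because C7 becomes trigonal in step 21.

Step 19
Reactants: 30 (1R,6R)-4-bromo-1-hydroxy-1,5,5,9-tetramethylspiro[5.5]undeca-3,8-dien-2-one
Product: 31 bridged bromo ether (2-oxabicyclo[2.2.2]octane from the C7 oxygen to C3, bromine on C2; 2S,3S,6R,7R in skeleton numbering)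
Conditions: NBS, CH2Cl2, 0 °C, dark
Reagents that add atoms: N-bromosuccinimide, O=C1CCC(=O)N1Br
Why: NBS transfers Br+ reversibly to either face of the C2=C3 alkene; only the bromonium ion on the C11 face has the C7 hydroxyl placed behind C3, and anti opening at the tertiary carbon forms the C3–O and C2–Br bonds. The closest known reaction type is the etherification of alpha-terpineol-type 4-(1-hydroxyalkyl)cyclohexenes with N-bromosuccinimide or phenylselenenyl halides to 2-substituted 1,8-cineoles. The one ring closed is the 2-oxabicyclo[2.2.2]octane: oxygen attacks C3 through a boat of ring A in a six-membered closure that is exo with respect to the C5–C4 tether, whereas attack at C2 would give a five-membered ether and is disfavoured because the positive charge sits on tertiary C3. C3 is set by C6 through the tether, since oxygen can arrive only on the C7 face, and C2 is set by C3 through anti addition, so bromine ends cis to C11. The step needs chemoselectivity for the ring A alkene, which the electron-poor bromoenone secures. It also needs the unproductive bromonium ion on the C7 face to revert and not be trapped, which a non-nucleophilic dry solvent should secure. No enolisable position is left beside the ketone (C7 is quaternary, C9 vinylic), so alpha-bromination cannot compete, and either C7 epimer can reach C3 because ring B can flip to place the hydroxyl anti to C11.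

Step 20
Reactants: 31 bridged bromo ether
Product: 32 (1R,6R,8S,9S)-4,8-dibromo-9-chloro-1-hydroxy-1,5,5,9-tetramethylspiro[5.5]undec-3-en-2-one
Conditions: TiCl4, CH2Cl2, −78 to −40 °C; then H2O
Reagents that add atoms: titanium tetrachloride, Cl[Ti](Cl)(Cl)Cl
Why: Proposed new method: TiCl4 should bind the C8 carbonyl and the ether oxygen as a five-membered chelate, and ionisation can then occur only at C3, because the C2–Br bond is antiperiplanar to C3–O and gives a bromonium ion on the C11 face, whereas a cation at C7 would sit beside the complexed carbonyl; chloride from the titanate on the departing oxygen opens the bromonium ion at the tertiary carbon from the C7 face, so C3 is substituted with overall retention and chlorine ends trans to bromine; the closest known reaction types are the cleavage of 1,8-cineole-type tertiary ethers to tertiary chlorides by hydrogen chloride or Lewis acids and the retentive substitution of beta-bromo alcohols and their esters through bromonium ions (neighbouring-group participation), and the combination has not been shown on a 2-bromocineole ether.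

Step 21
Reactants: 32 (1R,6R,8S,9S)-4,8-dibromo-9-chloro-1-hydroxy-1,5,5,9-tetramethylspiro[5.5]undec-3-en-2-one
Product: 33 (6S,8S,9S)-4,8-dibromo-9-chloro-5,5,9-trimethyl-1-methylidenespiro[5.5]undec-3-en-2-one
Conditions: Burgess reagent, toluene, 60 °C
Reagents that add atoms: none
Why: Burgess dehydration (syn elimination through the sulfamate ester); only C14 carries beta-hydrogens, so the exocyclic methylene is the sole possible alkene. The neutral conditions should spare the tertiary chloride, the secondary bromide and the dienone.

## Compound list

1 | 3-ethoxycyclohex-2-en-1-one | CCOC1=CC(=O)CCC1 | starting material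
2 | vinylmagnesium bromide | C=C[Mg]Br | starting material
3 | 3-ethoxy-1-vinylcyclohex-2-en-1-ol (racemic, present as its bromomagnesium alkoxide; not isolated) | CCOC1=CC(O)(C=C)CCC1 | intermediate
4 | 3-vinylcyclohex-2-en-1-one | C=CC1=CC(=O)CCC1 | intermediate
5 | (R)-3-vinylcyclohex-2-en-1-ol | C=CC1=C[C@H](O)CCC1 | intermediate
6 | isobutyryl chloride | CC(C)C(Cl)=O | starting material
7 | (R)-3-vinylcyclohex-2-en-1-yl 2-methylpropanoate | C=CC1=C[C@H](OC(=O)C(C)C)CCC1 | intermediate
8 | trimethylsilyl ketene acetal of 7 (not isolated) | C=CC1=C[C@H](OC(O[Si](C)(C)C)=C(C)C)CCC1 | intermediate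
9 | trimethylsilyl 2-methyl-2-[(1R)-1-vinylcyclohex-2-en-1-yl]propanoate (not isolated) | C=C[C@@]1(C(C)(C)C(=O)O[Si](C)(C)C)C=CCCC1 | intermediate
10 | 2-methyl-2-[(1R)-1-vinylcyclohex-2-en-1-yl]propanoic acid | C=C[C@@]1(C(C)(C)C(=O)O)C=CCCC1 | intermediate
11 | bis(9-borabicyclo[3.3.1]nonane) adduct of 10, B-alkyl at C8 and acyloxyborane at the carboxyl (not isolated) | O=C(OB1C2CCCC1CCC2)C(C)(C)[C@]3(CCB4C5CCCC4CCC5)C=CCCC3 | intermediate
12 | 2-[(1R)-1-(2-hydroxyethyl)cyclohex-2-en-1-yl]-2-methylpropanoic acid (not isolated) | OCC[C@@]1(C(C)(C)C(=O)O)C=CCCC1 | intermediate
13 | (6R)-1,1-dimethyl-3-oxaspiro[5.5]undec-7-en-2-one | O=C1OCC[C@]2(C=CCCC2)C1(C)C | intermediate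
14 | (6R)-1,1-dimethyl-3-oxaspiro[5.5]undec-7-ene-2,9-dione | O=C1OCC[C@]2(C=CC(=O)CC2)C1(C)C | intermediate
15 | lithium C2=C3 enolate of the reduced enone (not isolated) | O=C1OCC[C@]2(CC=C(O[Li])CC2)C1(C)C | intermediate
16 | (6S)-1,1-dimethyl-2-oxo-3-oxaspiro[5.5]undec-8-en-9-yl trifluoromethanesulfonate | O=C1OCC[C@]2(CC=C(OS(=O)(=O)C(F)(F)F)CC2)C1(C)C | intermediate
17 | (6S)-1,1,9-trimethyl-3-oxaspiro[5.5]undec-8-en-2-one | O=C1OCC[C@]2(CC=C(C)CC2)C1(C)C | intermediate
18 | 3-[(1S)-1-(2-hydroxyethyl)-4-methylcyclohex-3-en-1-yl]-3-methylbutan-2-one (in equilibrium with its cyclic hemiketal) | OCC[C@@]1(C(C)(C)C(C)=O)CC=C(C)CC1 | intermediate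
19 | 2-[(1S)-4-methyl-1-(2-methyl-3-oxobutan-2-yl)cyclohex-3-en-1-yl]acetaldehyde | O=CC[C@@]1(C(C)(C)C(C)=O)CC=C(C)CC1 | intermediate
20 | (6S)-4-hydroxy-1,1,9-trimethylspiro[5.5]undec-8-en-2-one (C4 carbinol epimers) | OC1CC(=O)C(C)(C)[C@]2(C1)CC=C(C)CC2 | intermediate
21 | (6S)-1,1,9-trimethyl-4-(triethylsilyloxy)spiro[5.5]undec-8-en-2-one (C4 epimers) | CC[Si](CC)(CC)OC1CC(=O)C(C)(C)[C@]2(C1)CC=C(C)CC2 | intermediate
22 | potassium C9=C10 enolate of 21 (not isolated) | CC[Si](CC)(CC)OC1C=C(O[K])C(C)(C)[C@]2(C1)CC=C(C)CC2 | intermediate
23 | (6S)-1,1,9-trimethyl-4-(triethylsilyloxy)spiro[5.5]undeca-2,8-dien-2-yl trifluoromethanesulfonate (C4 epimers) | CC[Si](CC)(CC)OC1C=C(OS(=O)(=O)C(F)(F)F)C(C)(C)[C@]2(C1)CC=C(C)CC2 | intermediate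
24 | [(6S)-2-bromo-1,1,9-trimethylspiro[5.5]undeca-2,8-dien-4-yl]oxytriethylsilane (C4 epimers) | CC[Si](CC)(CC)OC1C=C(Br)C(C)(C)[C@]2(C1)CC=C(C)CC2 | intermediate
25 | (6S)-2-bromo-1,1,9-trimethylspiro[5.5]undeca-2,8-dien-4-ol (C4 epimers) | OC1C=C(Br)C(C)(C)[C@]2(C1)CC=C(C)CC2 | intermediate
26 | (6S)-4-bromo-5,5,9-trimethylspiro[5.5]undeca-3,8-dien-2-one | O=C1C=C(Br)C(C)(C)[C@]2(C1)CC=C(C)CC2 | intermediate
27 | lithium cross-conjugated dienolate of 26 (not isolated) | [Li]OC1=C[C@]2(CC=C(C)CC2)C(C)(C)C(Br)=C1 | intermediate
28 | (6S)-4-bromo-1,5,5,9-tetramethylspiro[5.5]undeca-3,8-dien-2-one (C1 epimers) | CC1C(=O)C=C(Br)C(C)(C)[C@@]12CC=C(C)CC2 | intermediate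
29 | potassium C7=C8 enolate of 28 (not isolated) | CC1=C(O[K])C=C(Br)C(C)(C)[C@@]12CC=C(C)CC2 | intermediate
30 | (1R,6R)-4-bromo-1-hydroxy-1,5,5,9-tetramethylspiro[5.5]undeca-3,8-dien-2-one (drawn epimer; its C1 epimer accompanies it) | CC1=CC[C@@]2(CC1)[C@@](C)(O)C(=O)C=C(Br)C2(C)C | intermediate
31 | bridged bromo ether: 2-oxabicyclo[2.2.2]octane from the C7 oxygen to C3 with bromine on C2, fused to the bromoenone ring (2S,3S,6R,7R in skeleton numbering) | C[C@]12CC[C@]3(C[C@@H]1Br)[C@@](C)(O2)C(=O)C=C(Br)C3(C)C | intermediate
32 | (1R,6R,8S,9S)-4,8-dibromo-9-chloro-1-hydroxy-1,5,5,9-tetramethylspiro[5.5]undec-3-en-2-one | C[C@]1(O)C(=O)C=C(Br)C(C)(C)[C@]12CC[C@](C)(Cl)[C@@H](Br)C2 | intermediate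
33 | (6S,8S,9S)-4,8-dibromo-9-chloro-5,5,9-trimethyl-1-methylidenespiro[5.5]undec-3-en-2-one | C=C1C(=O)C=C(Br)C(C)(C)[C@]12CC[C@](C)(Cl)[C@@H](Br)C2 | target

## Step count and least certain steps

Total step count: 21. Longest linear sequence: 21 (the route is fully linear).

**Step 20 (ether to chloride).** The bromonium ion may lose a proton to give an allylic bromide or return to the ether instead of taking up chloride, because chloride delivery competes with ion-pair collapse. Long exposure to the Lewis acid may also exchange halide at the vinylogous acyl bromide or shift the alpha-ketol. The fallback gives up the tether and uses known chemistry. It sets out from 30 (material already converted to 31 can be returned to 30 with zinc in acetic acid). Burgess dehydration of 30 gives 4-bromo-5,5,9-trimethyl-1-methylidenespiro[5.5]undeca-3,8-dien-2-one F1. Its ring A alkene is then bromochlorinated with tetrabutylammonium dichlorobromate in CH2Cl2 at low temperature (anti addition, bromine to C2, chlorine to C3). This comes back to the route at 33, at the price of poor facial selectivity and a diastereomer separation.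

**Step 19 (key step).** Capture by the hindered, electron-poor tertiary hydroxyl may be slow, so the bromonium ion on either face is intercepted by succinimide or loses a proton. The fallback raises the nucleophilicity of the oxygen by lowering the oxidation level at C8 for the moment. From 30, Luche reduction (NaBH4, CeCl3·7H2O, MeOH) gives the C8 carbinol, 4-bromo-1,5,5,9-tetramethylspiro[5.5]undeca-3,8-diene-1,2-diol F2. NBS then closes the same ether through the C7 hydroxyl (the C8 hydroxyl would need a seven-membered ring to reach C3), giving the C8 carbinol of the bromo ether F3. Dess–Martin oxidation of this allylic alcohol comes back to the route at 31.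

**Step 18 (hydroxylation).** The hindered C7–H may be deprotonated incompletely, and the potassium alkoxide formed may add to the sulfonimine by-product. The fallback oxidises a neutral enol derivative. From 28, Me3SiOTf and Et3N give the trimethylsilyl dienol ether F4, which is oxidised with dimethyldioxirane at −78 °C (Rubottom oxidation; the silyloxy diene should react faster than the ring A alkene). Acidic work-up comes back to the route at 30.

**Step 7 (reductive triflation).** Hydride may add 1,2 because C1 adjoins the quaternary centre, and any proton exchange of the enolate before triflation would scramble the two arms of ring A and erode C6. The fallback separates reduction from triflation. From 14, RhCl(PPh3)3-catalysed 1,4-hydrosilylation with Et3SiH gives the isolable triethylsilyl enol ether F5. CsF with PhNTf2 converts it into the triflate and comes back to the route at 16.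

**Step 14 (triflate to bromide).** Oxidative addition to the triflate beside the gem-dimethyl carbon may be slow and reduction to the alkene may take over. The fallback goes through tin. From 23, Pd(PPh3)4 (zerovalent palladium), Me3SnSnMe3 and LiCl give the vinylstannane F6, and bromodestannylation with NBS comes back to the route at 24.

**Step 2 (enantioselective reduction).** Facial discrimination may be incomplete, since the two flanks of the carbonyl (CH=C and CH2) differ only modestly. The fallback is a kinetic resolution. From 4, Luche reduction gives racemic 3-vinylcyclohex-2-en-1-ol F7. Candida antarctica lipase B with vinyl acetate should acylate the (R)-enantiomer to (R)-3-vinylcyclohex-2-en-1-yl acetate F8. After separation, methanolysis (K2CO3, MeOH) comes back to the route at 5.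

## Further compounds

F1 | step 20 | (6S)-4-bromo-5,5,9-trimethyl-1-methylidenespiro[5.5]undeca-3,8-dien-2-one | C=C1C(=O)C=C(Br)C(C)(C)[C@@]12CC=C(C)CC2
F2 | step 19 | (1R,6R)-4-bromo-1,5,5,9-tetramethylspiro[5.5]undeca-3,8-diene-1,2-diol (C2 carbinol epimers) | CC1=CC[C@@]2(CC1)[C@@](C)(O)C(O)C=C(Br)C2(C)C
F3 | step 19 | C8 carbinol of bridged bromo ether 31 (C8 epimers) | C[C@]12CC[C@]3(C[C@@H]1Br)[C@@](C)(O2)C(O)C=C(Br)C3(C)C
F4 | step 18 | trimethylsilyl dienol ether of 28 | CC1=C(O[Si](C)(C)C)C=C(Br)C(C)(C)[C@@]12CC=C(C)CC2
F5 | step 7 | (6S)-1,1-dimethyl-9-(triethylsilyloxy)-3-oxaspiro[5.5]undec-8-en-2-one | O=C1OCC[C@]2(CC=C(O[Si](CC)(CC)CC)CC2)C1(C)C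
F6 | step 14 | triethyl[(6S)-1,1,9-trimethyl-2-(trimethylstannyl)spiro[5.5]undeca-2,8-dien-4-yl]oxysilane (C4 epimers) | CC[Si](CC)(CC)OC1C=C([Sn](C)(C)C)C(C)(C)[C@]2(C1)CC=C(C)CC2
F7 | step 2 | racemic 3-vinylcyclohex-2-en-1-ol | C=CC1=CC(O)CCC1
F8 | step 2 | (R)-3-vinylcyclohex-2-en-1-yl acetate | C=CC1=C[C@H](OC(C)=O)CCC1
A1 | alternative 1 | ring B bromide with C7 methylene and quaternary C6 carrying acetoxymethyl and ketal arms | C=C1CC[C@@H](Br)C(C)(C)[C@]1(COC(C)=O)CCC2(C)OCCO2
A2 | alternative 2 | spiro enone with ring A enone and ring B C10 ketone | O=C1C=C[C@@]2(CC1)CCCC(=O)C2(C)C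
A3 | alternative 2 | racemic 2,2-dimethyl-3-oxocyclohexane-1-carbaldehyde | O=CC1CCCC(=O)C1(C)C
A4 | alternative 2 | methyl vinyl ketone | C=CC(C)=O
A5 | alternative 3 | spirocyclic beta-bromoenone lacking the C7 methylene | O=C1C[C@@]2(CC[C@](C)(Cl)[C@@H](Br)C2)C(C)(C)C(Br)=C1
A6 | alternative 3 | bromoynone with isopropenyl group on C6 | C=C(C)[C@@]1(CC(=O)C#CBr)CC[C@](C)(Cl)[C@@H](Br)C1
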